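A direct plan would make the pyranone first and fuse ring A onto it at the end.
It would acylate the methyl ketone enolate of 4-(dimethylamino)-3-(p-tolylsulfinyl)but-3-en-2-one A1 with hexacosanoyl chloride A2 and close 2-pentacosyl-5-(p-tolylsulfinyl)-4H-pyran-4-one A3 with acid.
It would then add 1-methoxy-1,3-bis(trimethylsilyloxy)buta-1,3-diene A4 across C5=C6 of A3 and rely on two eliminations to aromatise.
The weakest step would be this ring A benzannulation: a 3-sulfinyl-4-pyranone has no record as a dienophile, the site and direction of ring closure would rest on argument alone, and it would be run last on the material carrying the costly C26 chain.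
Next would be the enolate acylation that brings in the chain: a push-pull enaminone enolate beside a sulfoxide and a waxy acid chloride at −78 °C would invite O-acylation and double acylation.
Third would be the run-up: six of seven operations would only build two reagents whose sulfinyl, dimethylamino, silyl and methoxy groups are all discarded.

**Plan of the new route**
The retrosynthesis cuts O1–C2 first and then both bonds of C4 (C4a–C4 and C3–C4): C4 becomes carbon monoxide, C2–C3 with the chain a terminal alkyne, and ring A a purchased aryl iodide.
The structure allows this because C4 is a ketone carbon bound only to aryl carbon C4a and to C3, C3 carries hydrogen, and the oxygens on C5, C7 and C8a are 1,3,5-related, so the ring A partner is symmetrical and either ortho oxygen can become O1.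
Ring A is present from the start, one palladium-catalysed three-component coupling joins all carbons of the target, and ring C closes last when the phenols are unmasked.
No ring is built onto a pyranone, no enolate is acylated, and no sulfinyl or silyl auxiliary is made; the chain enters as a robust alkyne from 1-hexacosanol.

Key step: step 3

Assumption: 1-hexacosanol, 2-iodo-1,3,5-trimethoxybenzene and carbon monoxide are taken as commercial; the target has no stereocentre, so none has to be set.

Step 1
Reactants: 1 1-hexacosanol
Product: 2 hexacosanal
Conditions: Dess–Martin periodinane (1.3 equiv), CH2Cl2/CHCl3, 35 °C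
Reagents that add atoms: none
Why: Dess–Martin oxidation of a primary alcohol should stop cleanly at the aldehyde under neutral, non-aqueous conditions, and gentle warming keeps the waxy C26 alcohol in solution.

Step 2
Reactants: 2 hexacosanal
Product: 3 heptacos-1-yne
Conditions: dimethyl (1-diazo-2-oxopropyl)phosphonate (1.3 equiv), K2CO3 (2 equiv), MeOH/THF 1:1, rt → 40 °C
Reagents that add atoms: dimethyl (1-diazo-2-oxopropyl)phosphonate, COP(=O)(OC)C(=[N+]=[N-])C(C)=O
Why: Seyferth–Gilbert homologation in the Ohira–Bestmann variant should turn the aldehyde into the terminal alkyne with one added carbon (Horner–Wadsworth–Emmons olefination to a diazoalkene, loss of nitrogen, 1,2-hydride shift of the alkylidene carbene), with THF as co-solvent for the long chain.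

Step 3
Reactants: 3 heptacos-1-yne; 4 2-iodo-1,3,5-trimethoxybenzene; 5 carbon monoxide
Product: 6 1-(2,4,6-trimethoxyphenyl)octacos-2-yn-1-one
Conditions: 3 (1.0 equiv), 4 (1.2 equiv), CO (5 bar), PdCl2(PPh3)2 (5 mol %), CuI (2 mol %), Et3N (3 equiv), THF, 45 °C
Reagents that add atoms: none
Why: Carbonylative Sonogashira coupling, a known three-component alkynone synthesis: the divalent palladium precatalyst is reduced in situ to zerovalent palladium, which inserts into the C–I bond of 4; CO then inserts into the aryl–palladium bond to give an aroylpalladium iodide (bond C4a–C4), the copper acetylide formed from 3, CuI and Et3N transfers its alkynyl group, and reductive elimination makes C4–C3. The closest known reaction type is this same coupling of electron-rich aryl iodides with terminal alkynes under CO. The step closes no ring and creates no stereocentre; ring C is closed in step 4 from the atoms assembled here. The selectivity needed is carbonylative over direct alkynylation and over oxidative dimerisation of 3: the electron-rich ring and the two ortho methoxy groups of 4 favour CO insertion and hinder alkynyl transfer to the crowded aryl–palladium centre, and CO pressure with exclusion of oxygen does the rest. Regiochemistry is not in question, since 4 is symmetrical and the terminal alkyne can react only at its CH end. The cheap iodide 4 is used in excess so that the chain-bearing alkyne is consumed.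

Step 4
Reactants: 6 1-(2,4,6-trimethoxyphenyl)octacos-2-yn-1-one
Product: 8 5,7-dihydroxy-2-pentacosyl-4H-chromen-4-one, via trihydroxyphenyl ynone 7 (not isolated)
Conditions: BBr3 (8 equiv), CH2Cl2, −78 °C → rt, then 40 °C; H2O, THF, rt, until ring closure is complete
Reagents that add atoms: none
Why: Lewis-acid cleavage of aryl methyl ethers by BBr3 should free all three phenols (the two ortho to the ketone with chelation assistance, the para one on warming), and in the acidic hydrolysis mixture an ortho phenol should add to the ynone by 6-endo-dig oxa-Michael closure, the mode that acid favours over the five-membered alternative; either ortho phenol gives the same chromone, and prior conjugate addition of bromide would not change the outcome because the adduct closes to the same ring.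

**Compound list**
1 | 1-hexacosanol | CCCCCCCCCCCCCCCCCCCCCCCCCCO | starting material
2 | hexacosanal | CCCCCCCCCCCCCCCCCCCCCCCCCC=O | intermediate
3 | heptacos-1-yne | CCCCCCCCCCCCCCCCCCCCCCCCCC#C | intermediate
4 | 2-iodo-1,3,5-trimethoxybenzene | COc1cc(OC)c(I)c(OC)c1 | starting material
5 | carbon monoxide | [C-]#[O+] | starting material
6 | 1-(2,4,6-trimethoxyphenyl)octacos-2-yn-1-one | CCCCCCCCCCCCCCCCCCCCCCCCCC#CC(=O)c1c(OC)cc(OC)cc1OC | intermediate
7 | 1-(2,4,6-trihydroxyphenyl)octacos-2-yn-1-one (not isolated; held as boron aryloxides until hydrolysis) | CCCCCCCCCCCCCCCCCCCCCCCCCC#CC(=O)c1c(O)cc(O)cc1O | intermediate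
8 | 5,7-dihydroxy-2-pentacosyl-4H-chromen-4-one | CCCCCCCCCCCCCCCCCCCCCCCCCc1cc(=O)c2c(O)cc(O)cc2o1 | target

Total step count: 4. Longest linear sequence: 4 (1 → 2 → 3 → 6 → 8).

**Steps most likely to fail**

Step 3. Oxidative addition at the doubly ortho-substituted, electron-rich iodide may be slow under CO, so that direct alkynylation without CO uptake or oxidative dimerisation of the alkyne takes over. The fallback sets out from 3 and returns at 6. Alkyne 3 would be deprotonated with n-BuLi in THF at −40 °C and added to commercial 2,4,6-trimethoxybenzaldehyde to give racemic 1-(2,4,6-trimethoxyphenyl)octacos-2-yn-1-ol F1. Oxidation of the propargylic alcohol with MnO2 in CH2Cl2 would give 6. C4 then arrives already bound to ring A and no gas or coupling catalyst is needed.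

Step 4. Cleavage of the methoxy group para to the ketone, which has no chelation assistance, may stall, the triple bond may be attacked by the boron halide before a phenol is free, or ring closure may go partly 5-exo. The fallback sets out from 6 and returns at 8, and separates the events. BCl3 (1.1 equiv, CH2Cl2, −78 → 0 °C) would cleave one ortho methoxy group only, giving 1-(2-hydroxy-4,6-dimethoxyphenyl)octacos-2-yn-1-one F2. Catalytic TfOH in CH2Cl2 would close it 6-endo to 5,7-dimethoxy-2-pentacosyl-4H-chromen-4-one F3. A pyridinium chloride melt at 190 °C would then cleave both remaining ethers of the stable chromone to 8.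

Step 2. The waxy aldehyde may stay out of solution in methanol and self-condense by aldol reaction under carbonate before it meets the diazophosphonate anion. The fallback sets out from 2 and returns at 3 by a Corey–Fuchs sequence in aprotic solvents. CBr4/PPh3 in CH2Cl2 would give 1,1-dibromoheptacos-1-ene F4. Treatment with n-BuLi (2.2 equiv) in THF, −78 °C → rt, then water, would give 3.

**Further compounds**
F1 | step 3 | 1-(2,4,6-trimethoxyphenyl)octacos-2-yn-1-ol (racemic) | CCCCCCCCCCCCCCCCCCCCCCCCCC#CC(O)c1c(OC)cc(OC)cc1OC
F2 | step 4 | 1-(2-hydroxy-4,6-dimethoxyphenyl)octacos-2-yn-1-one | CCCCCCCCCCCCCCCCCCCCCCCCCC#CC(=O)c1c(O)cc(OC)cc1OC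
F3 | step 4 | 5,7-dimethoxy-2-pentacosyl-4H-chromen-4-one | CCCCCCCCCCCCCCCCCCCCCCCCCc1cc(=O)c2c(OC)cc(OC)cc2o1
F4 | step 2 | 1,1-dibromoheptacos-1-ene | CCCCCCCCCCCCCCCCCCCCCCCCCC=C(Br)Br
A1 | direct plan | 4-(dimethylamino)-3-(p-tolylsulfinyl)but-3-en-2-one | CC(=O)C(=CN(C)C)S(=O)c1ccc(C)cc1
A2 | direct plan | hexacosanoyl chloride | CCCCCCCCCCCCCCCCCCCCCCCCCC(=O)Cl
A3 | direct plan | 2-pentacosyl-5-(p-tolylsulfinyl)-4H-pyran-4-one | CCCCCCCCCCCCCCCCCCCCCCCCCc1cc(=O)c(S(=O)c2ccc(C)cc2)co1
A4 | direct plan | 1-methoxy-1,3-bis(trimethylsilyloxy)buta-1,3-diene | COC(O[Si](C)(C)C)=CC(=C)O[Si](C)(C)C
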